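## Retrosynthetic overview

- The three N‑methyl groups come off last: the target is the exhaustive reductive methylation product of the tri‑secondary‑amine macrolactam.
- The only ring (17‑membered) is made in one flask from unprotected spermine and an activated (E)‑hexadec‑2‑enoyl unit, as in the presumed biogenesis (polyamine plus 2‑enoyl thioester).
- Order of ring‑forming bonds: first the C4–N5 bond by a catalytic enantioselective aza‑Michael addition, which sets C4 (R); then the N1–C2 amide bond by macrolactamization with loss of the activating group.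
- The activated enoyl unit is the N‑enoyl oxazolidin‑2‑one, a thioester surrogate that chelates the chiral palladium catalyst, made from (E)‑hexadec‑2‑enoic acid.

Assumption: (E)‑hexadec‑2‑enoic acid and spermine are bought as catalogue reagents, and the catalyst [{Pd((S)‑BINAP)(μ‑OH)}2](OTf)2 is made beforehand from PdCl2((S)‑BINAP) and AgOTf and is not counted as a step.

## Route

Step 1
Reactants: 1 (E)‑hexadec‑2‑enoic acid; 2 oxazolidin‑2‑one
Product: 4 3‑[(E)‑hexadec‑2‑enoyl]oxazolidin‑2‑one, via mixed pivalic anhydride 3 (not isolated)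
Conditions: PivCl, Et3N, THF, −20 °C; then LiCl, 2, −20 °C → rt
Reagents that add atoms: none
Why: Mixed‑anhydride N‑acylation, in which the LiCl/Et3N‑activated oxazolidinone attacks the less hindered enoyl carbonyl of the pivalic anhydride under conditions mild enough to keep the E‑alkene in conjugation.

Step 2
Reactants: 4 3‑[(E)‑hexadec‑2‑enoyl]oxazolidin‑2‑one; 5 spermine
Product: 8 (4R)‑4‑tridecyl‑1,5,9,14‑tetraazacycloheptadecan‑2‑one, via spermine tetrakis(triflate) 6 (not isolated), via Michael adduct tetrakis(triflate) 7 (not isolated)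
Conditions: 5 (1.2 equiv), TfOH (4.0 equiv per 5), THF, 0 °C; 4, [{Pd((S)‑BINAP)(μ‑OH)}2](OTf)2 (5 mol%), rt, 48 h; then iPr2NEt (6 equiv), MeCN (2 mM), 45 °C
Reagents that add atoms: none
Why: Proposed new method: with all four nitrogens kept as triflate salts the hydroxo‑bridged divalent palladium complex releases only a trace of free amine, so there is no racemic background and no catalyst‑binding polyamine, and the least hindered terminal NH2 adds to C3 of the O,O‑chelated s‑cis imide on the re face left open by the equatorial P‑phenyl groups of (S)‑BINAP, which sets that carbon (C4 of the ring) as R; adding base then frees the distal NH2, which closes the 17‑membered lactam by acyl substitution on the imide with loss of oxazolidin‑2‑one, primary NH2 acylating far faster than the hindered secondary nitrogens that would give 8‑ or 13‑membered rings; the closest known reaction types are the palladium–BINAP‑catalysed enantioselective aza‑Michael addition of amine triflate salts (anilines, benzylamine) to 3‑alkenoyloxazolidin‑2‑ones and the aza‑Michael/macrolactamization pairing of spermine with enoates used for racemic spermine lactams.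

Step 3
Reactants: 8 (4R)‑4‑tridecyl‑1,5,9,14‑tetraazacycloheptadecan‑2‑one
Product: 9 (4R)‑5,9,14‑trimethyl‑4‑tridecyl‑1,5,9,14‑tetraazacycloheptadecan‑2‑one (target)
Conditions: 37% aq. HCHO (10 equiv), HCO2H, 90 °C
Reagents that add atoms: formaldehyde, C=O
Why: Eschweiler–Clarke reductive methylation, in which each secondary amine forms a methyleneiminium ion (any aminal reverts to it in hot acid) that formate reduces irreversibly with loss of CO2, while the amide N–H is not methylated and the C4 stereocentre is not involved.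

## Compound list

1 | (E)‑hexadec‑2‑enoic acid | CCCCCCCCCCCCC/C=C/C(=O)O | starting material
2 | oxazolidin‑2‑one | O=C1NCCO1 | starting material
3 | (E)‑hexadec‑2‑enoic pivalic anhydride | CCCCCCCCCCCCC/C=C/C(=O)OC(=O)C(C)(C)C | intermediate
4 | 3‑[(E)‑hexadec‑2‑enoyl]oxazolidin‑2‑one | CCCCCCCCCCCCC/C=C/C(=O)N1CCOC1=O | intermediate
5 | spermine, N1,N1'‑(butane‑1,4‑diyl)bis(propane‑1,3‑diamine) | NCCCNCCCCNCCCN | starting material
6 | spermine tetrakis(trifluoromethanesulfonate) | [NH3+]CCC[NH2+]CCCC[NH2+]CCC[NH3+].[O-]S(=O)(=O)C(F)(F)F.[O-]S(=O)(=O)C(F)(F)F.[O-]S(=O)(=O)C(F)(F)F.[O-]S(=O)(=O)C(F)(F)F | intermediate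
7 | 3‑[(3R)‑3‑{[3‑({4‑[(3‑aminopropyl)amino]butyl}amino)propyl]amino}hexadecanoyl]oxazolidin‑2‑one tetrakis(trifluoromethanesulfonate) | CCCCCCCCCCCCC[C@H](CC(=O)N1CCOC1=O)[NH2+]CCC[NH2+]CCCC[NH2+]CCC[NH3+].[O-]S(=O)(=O)C(F)(F)F.[O-]S(=O)(=O)C(F)(F)F.[O-]S(=O)(=O)C(F)(F)F.[O-]S(=O)(=O)C(F)(F)F | intermediate
8 | (4R)‑4‑tridecyl‑1,5,9,14‑tetraazacycloheptadecan‑2‑one | CCCCCCCCCCCCC[C@@H]1CC(=O)NCCCNCCCCNCCCN1 | intermediate
9 | (4R)‑5,9,14‑trimethyl‑4‑tridecyl‑1,5,9,14‑tetraazacycloheptadecan‑2‑one | CCCCCCCCCCCCC[C@@H]1CC(=O)NCCCN(C)CCCCN(C)CCCN1C | target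

## Step count and risks

Total step count: 3. Longest linear sequence: 3 (1 → 4 → 8 → 9).

**Step 2 (highest risk).** Possible failures:
- the polyammonium salt may starve or bind the palladium catalyst;
- an internal NH may add in place of the terminal NH2;
- the ee may be low; the (S)‑ligand is chosen from a quadrant analysis and not from a measured result, and if the sense of induction proves opposite, the (R)‑BINAP complex is used;
- after neutralisation the C3 amine may attack the ring carbonyl of the imide before the large ring closes.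

The fallback sets out from 1 (with 5) and comes back at 8; it gives up the catalytic control and the imide. Fischer esterification of 1 (MeOH, cat. H2SO4, reflux) gives methyl (E)‑hexadec‑2‑enoate F1. Uncatalysed aza‑Michael addition of excess free‑base 5 (3 equiv, MeOH, rt → 50 °C) gives racemic methyl 3‑{[3‑({4‑[(3‑aminopropyl)amino]butyl}amino)propyl]amino}hexadecanoate F2 through the terminal nitrogen. Template macrolactamization with Sb(OEt)3 (toluene, 80 °C) gives racemic 4‑tridecyl‑1,5,9,14‑tetraazacycloheptadecan‑2‑one F3. Preparative chromatography on a chiral stationary phase separates 8 from (4S)‑4‑tridecyl‑1,5,9,14‑tetraazacycloheptadecan‑2‑one F4, which is discarded.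

**Step 3.** Exhaustive methylation of three secondary amines beside an amide N–H may stop at methylene‑bridged aminals (N5/N9 or N14/N1) or give N‑formyl by‑products.

The fallback sets out from 4 and comes back at 9; it brings two of the methyl groups in with the polyamine, so that only one nitrogen is methylated at the end. Commercial N,N'‑dimethylbutane‑1,4‑diamine is bis‑cyanoethylated with acrylonitrile (EtOH, rt) to 3,3'‑[butane‑1,4‑diylbis(methylazanediyl)]dipropanenitrile F5. Hydrogenation (H2, Raney Ni, NH3/MeOH) gives N1,N1'‑(butane‑1,4‑diyl)bis(N1‑methylpropane‑1,3‑diamine) F6. Under the conditions of step 2 its tetrakis(trifluoromethanesulfonate) F7 adds to 4 to give 3‑[(3R)‑3‑({3‑[{4‑[(3‑aminopropyl)(methyl)amino]butyl}(methyl)amino]propyl}amino)hexadecanoyl]oxazolidin‑2‑one tetrakis(trifluoromethanesulfonate) F8. Neutralisation closes this to (4R)‑9,14‑dimethyl‑4‑tridecyl‑1,5,9,14‑tetraazacycloheptadecan‑2‑one F9; here only primary NH2 groups can add or be acylated. One reductive methylation at N5 (aq. HCHO, NaBH(OAc)3, 1,2‑dichloroethane, rt) then gives 9.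

**Step 1.** The activated enoyl unit may pick up chloride or oxazolidinone at C3, or lose alkene geometry.

The fallback sets out from 2 and comes back at 4; it forms the C2=C3 bond by olefination and does not start from the unsaturated acid. Compound 2 is N‑acylated with bromoacetyl bromide (n‑BuLi, THF, −78 °C) to 3‑(bromoacetyl)oxazolidin‑2‑one F10. Arbuzov reaction with P(OEt)3 (neat, 90 °C) gives diethyl [2‑oxo‑2‑(2‑oxooxazolidin‑3‑yl)ethyl]phosphonate F11. Masamune–Roush Horner–Wadsworth–Emmons olefination with commercial tetradecanal (LiCl, iPr2NEt, MeCN, rt) gives 4 as the E isomer.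

## Further compounds

F1 | step 2 | methyl (E)‑hexadec‑2‑enoate | CCCCCCCCCCCCC/C=C/C(=O)OC
F2 | step 2 | racemic methyl 3‑{[3‑({4‑[(3‑aminopropyl)amino]butyl}amino)propyl]amino}hexadecanoate | CCCCCCCCCCCCCC(CC(=O)OC)NCCCNCCCCNCCCN
F3 | step 2 | racemic 4‑tridecyl‑1,5,9,14‑tetraazacycloheptadecan‑2‑one | CCCCCCCCCCCCCC1CC(=O)NCCCNCCCCNCCCN1
F4 | step 2 | (4S)‑4‑tridecyl‑1,5,9,14‑tetraazacycloheptadecan‑2‑one | CCCCCCCCCCCCC[C@H]1CC(=O)NCCCNCCCCNCCCN1
F5 | step 3 | 3,3'‑[butane‑1,4‑diylbis(methylazanediyl)]dipropanenitrile | N#CCCN(C)CCCCN(C)CCC#N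
F6 | step 3 | N1,N1'‑(butane‑1,4‑diyl)bis(N1‑methylpropane‑1,3‑diamine) | NCCCN(C)CCCCN(C)CCCN
F7 | step 3 | N1,N1'‑(butane‑1,4‑diyl)bis(N1‑methylpropane‑1,3‑diamine) tetrakis(trifluoromethanesulfonate) | [NH3+]CCC[NH+](C)CCCC[NH+](C)CCC[NH3+].[O-]S(=O)(=O)C(F)(F)F.[O-]S(=O)(=O)C(F)(F)F.[O-]S(=O)(=O)C(F)(F)F.[O-]S(=O)(=O)C(F)(F)F
F8 | step 3 | 3‑[(3R)‑3‑({3‑[{4‑[(3‑aminopropyl)(methyl)amino]butyl}(methyl)amino]propyl}amino)hexadecanoyl]oxazolidin‑2‑one tetrakis(trifluoromethanesulfonate) | CCCCCCCCCCCCC[C@H](CC(=O)N1CCOC1=O)[NH2+]CCC[NH+](C)CCCC[NH+](C)CCC[NH3+].[O-]S(=O)(=O)C(F)(F)F.[O-]S(=O)(=O)C(F)(F)F.[O-]S(=O)(=O)C(F)(F)F.[O-]S(=O)(=O)C(F)(F)F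
F9 | step 3 | (4R)‑9,14‑dimethyl‑4‑tridecyl‑1,5,9,14‑tetraazacycloheptadecan‑2‑one | CCCCCCCCCCCCC[C@@H]1CC(=O)NCCCN(C)CCCCN(C)CCCN1
F10 | step 1 | 3‑(bromoacetyl)oxazolidin‑2‑one | O=C(CBr)N1CCOC1=O
F11 | step 1 | diethyl [2‑oxo‑2‑(2‑oxooxazolidin‑3‑yl)ethyl]phosphonate | CCOP(=O)(OCC)CC(=O)N1CCOC1=O
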